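Reckon the small thing here, what is not target, and let the large one follow.

in all of them: gas 0.22 mM (held)

| flask | solid substrate | remark | time |
|---|---|---|---|
| larch | 2.5 mM | run made earlier |  |
| birch | 3.8 mM | run made earlier |  |
| flask | 5.0 mM |  | 12 min |

| run | time / min | solid substrate / % | target / % |
|---|---|---|---|
| larch | 1.00 | 0 | 72.9 |
| larch | 1.50 | 2.3 | 74.3 |
| larch | 2.50 | 0.3 | 78.5 |
| larch | 4.00 | 0.5 | 78.5 |
| larch | 8.00 | 0.5 | 81.1 |
| larch | 12.0 | 0 | 79.5 |
| birch | 0.833 | 2.0 | 65.9 |
| birch | 2.50 | 0 | 79.0 |
| birch | 4.00 | 0 | 80.6 |
| birch | 6.00 | 1.0 | 82.0 |
| birch | 10.0 | 0 | 80.8 |
| birch | 12.0 | 0 | 80.1 |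

(each reading ± 1 percentage point)

- at the start none of the solid substrate is in solution
- at the start none of the gas is in solution
- what has only dissolved of solid substrate counts as not reacted
- a reading or a percentage of target counts all its forms, free or not
- the reaction counts as stopped when no species that holds the solid substrate changes by six tenths of a point or more over the second half of the time

1. why nothing more happens at 12 min, or that something still does (for what has run out or reacted, a solid counts together with what of it has only dissolved) (forward and back rates have come level / all of the solid substrate has reacted / it is still moving)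
2. part of the solid substrate that has turned into other species by 12 min (what has only dissolved does not count)
3. the target standing at 12 min, as a percentage of the solid substrate charged

At 12.0 min the larch run reads 0 % solid substrate and 79.5 % target, and the birch run reads 0 % and 80.1 %. The solid reads as gone within scatter, yet 20.5 % and 19.9 % of the charge are not in the target readings. The rest goes unread, but it can be measured against the target. The last two readings average 80.3 % target in larch and 80.5 % in birch, so the rest per part of target is 0.245 and 0.242, although the charges are 2.5 mM and 3.8 mM. Pooled, 80.4 % target gives 0.244, which we call the spill: the rest standing per part of target at this gas. Our own reckoning for the new flask is then a target of 80.4 % and a rest of 0.981 mM.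

The forecast says all of the solid substrate has reacted, with 99.8 % converted and 80.3 % target: “the substrate has simply run out”.

In the new flask forward and back rates have come level, with 94.2 % converted and 82.5 % target. In this flask starting material stands at 5.79 % at 12.0 min and 5.79 % at 120 min, and crystals, counted in the target, hold 8.52 % of the charge at 12.0 min. Without the crystals, target in solution is 3.70 mM, and the spill on that gives a rest of 18.1 % of the charge, against 17.5 % standing.

    starting material + reagent ⇌ target (K = 58100 M⁻¹, k = 376 M⁻¹ s⁻¹)
    starting material + reagent ⇌ isomer of the product (K = 9170 M⁻¹, k = 150 M⁻¹ s⁻¹)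
    crystals ⇌ target, rate k3*(cs3 - [target]) while solid is left; crystals form when [target] > cs3 (solubility = 3.70 mM, k = 1.05 s⁻¹)
    solid substrate ⇌ starting material, rate k4*(cs4 - [starting material]) while solid is left; crystals form when [starting material] > cs4 (solubility = 1.60 mM, k = 0.429 s⁻¹)
    gas ⇌ reagent, rate k5*(csat - [reagent]) (kL = 1.01 s⁻¹)

In the neighbour with 8.5 mM solid substrate, crystals hold 46.2 %, so we take target in solution at its solubility limit, 3.7 mM. The spill then gives a rest of 0.903 mM, hence 89.4 % target, and the computed flask gives 89.7 %.

(The runs are calculated from invented constants; the scatter is artificial.)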